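The target is cut at C2–C3 and O1–C2 of ring C. C3 sits between C2, which carries ring B and O1, and the diarylmethine C4, which joins ring A to C8 of ring D. A nitro group placed on C3 makes that carbon nucleophilic, then turns C2 into a Michael acceptor for the ring A phenol, and finally gives way to oxygen. One operation therefore joins 4-benzyloxybenzaldehyde to a 2,2-diaryl-1-nitroethane, closes ring C and lets the catalytically set C4 dictate C2 and C3 by equilibration. The precursor is that nitroethane: C4 (S), ring A with its only free phenol, and a perbenzylated epicatechin-8-yl group.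

Key step: step 7

Configuration check: the target reads (2R,3R,4S) in rings A/B/C, with the C2 aryl, the C3 OH and the C4 aryl all on the α face, and (2R,3R) in rings D/E/F. Accordingly 10 is (S) at C4, 13 is (2R,3S,4S), 15 is (2R,4S) and 16 is (2R,3R,4S).
Design remark: O3 of ring F is benzylated as well, so 10 offers a single O–H to step 7 and one hydrogenolysis ends the route.
Assumption: the quinine-derived thiourea is taken to direct attack to the Si face of C4 in 8. If it favours the Re face, its quinidine-derived pseudo-enantiomer is used, and C4 is assigned on 10 before going on.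

Step 1
Reactants: 1 (−)-epicatechin
Product: 2 5,7,3',4'-tetra-O-benzyl-(−)-epicatechin
Conditions: BnBr (4.4 equiv), K2CO3, DMF, 0 °C to rt, argon
Reagents that add atoms: benzyl bromide, BrCc1ccccc1
Why: Williamson etherification in which K2CO3 deprotonates only the four phenols and leaves the C3 alcohol untouched, while the mild base and exclusion of air should prevent opening of ring F, so that C2 and C3 stay (2R,3R).

Step 2
Reactants: 2 5,7,3',4'-tetra-O-benzyl-(−)-epicatechin
Product: 3 3,5,7,3',4'-penta-O-benzyl-(−)-epicatechin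
Conditions: NaH, BnBr, DMF, 0 °C to rt
Reagents that add atoms: benzyl bromide, BrCc1ccccc1
Why: Williamson etherification of the secondary alkoxide; with no free phenol left the chroman cannot open to a quinone methide under NaH, so both stereocentres are retained.

Step 3
Reactants: 3 3,5,7,3',4'-penta-O-benzyl-(−)-epicatechin
Product: 4 8-bromo-3,5,7,3',4'-penta-O-benzyl-(−)-epicatechin
Conditions: NBS (1.0 equiv), CH2Cl2, −78 °C to rt
Reagents that add atoms: N-bromosuccinimide, O=C1CCC(=O)N1Br
Why: Electrophilic aromatic bromination that goes to the phloroglucinol-type ring D, the most electron-rich arene, and there to C8, the position known to react first in O-benzylated flavan-3-ols with one equivalent of NBS at low temperature.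

Step 4
Reactants: 4 8-bromo-3,5,7,3',4'-penta-O-benzyl-(−)-epicatechin
Product: 6 8-formyl-3,5,7,3',4'-penta-O-benzyl-(−)-epicatechin, via aryllithium 5 (not isolated)
Conditions: n-BuLi (1.1 equiv), THF, −78 °C; DMF, −78 to 0 °C; H2O
Reagents that add atoms: N,N-dimethylformamide, CN(C)C=O
Why: Bromine–lithium exchange outruns benzylic deprotonation at −78 °C, and the aryllithium, flanked by two coordinating oxygens, is formylated by DMF (Bouveault-type aldehyde synthesis), the aldehyde being released from the hemiaminal alkoxide on quenching.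

Step 5
Reactants: 6 8-formyl-3,5,7,3',4'-penta-O-benzyl-(−)-epicatechin; 7 nitromethane
Product: 8 8-[(E)-2-nitrovinyl]-3,5,7,3',4'-penta-O-benzyl-(−)-epicatechin
Conditions: NH4OAc, MeNO2 (solvent), 95 °C
Reagents that add atoms: none
Why: Henry condensation with dehydration in the same flask, routine for 2,4,6-trialkoxybenzaldehydes, which should give the (E)-nitroalkene as the conjugated thermodynamic isomer.

Step 6
Reactants: 8 8-[(E)-2-nitrovinyl]-3,5,7,3',4'-penta-O-benzyl-(−)-epicatechin; 9 3-(benzyloxy)phenol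
Product: 10 (S)-2-[4-(benzyloxy)-2-hydroxyphenyl]-2-(3,5,7,3',4'-penta-O-benzylepicatechin-8-yl)-1-nitroethane
Conditions: 9 (3 equiv), quinine-derived 3,5-bis(trifluoromethyl)phenyl thiourea (20 mol %), 4 Å MS, toluene (1 M), 40 °C; chromatography
Reagents that add atoms: none
Why: Asymmetric Friedel–Crafts conjugate alkylation of an electron-rich phenol with a nitroalkene under bifunctional catalysis, in which the thiourea binds the nitro group and the quinuclidine nitrogen binds the phenol O–H, so that C6 of 9 (ortho to OH, para to OBn) is delivered to the Si face of the β-carbon and C4 becomes (S), any minor C4 epimer being a diastereomer that chromatography removes.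

Step 7
Reactants: 10 (S)-2-[4-(benzyloxy)-2-hydroxyphenyl]-2-(3,5,7,3',4'-penta-O-benzylepicatechin-8-yl)-1-nitroethane; 11 4-(benzyloxy)benzaldehyde
Product: 13 (2R,3S,4S)-7-benzyloxy-2-(4-benzyloxyphenyl)-3-nitro-4-(3,5,7,3',4'-penta-O-benzylepicatechin-8-yl)chroman, via nitroalkene 12 (not isolated)
Conditions: 11 (1.5 equiv), piperidine (0.3 equiv), AcOH (0.3 equiv), 4 Å MS, toluene, 60 °C
Reagents that add atoms: none
Why: Piperidine converts 11 into its iminium ion, the nitronate of 10 adds through C3, and loss of piperidine (or of water from the nitro-aldol) leaves nitroalkene 12, whose benzylic carbon C2 is attacked by the ring A phenol before the new nitronate is protonated at C3. The closest known reaction types are the amine-catalysed Henry condensation of primary nitroalkanes with aryl aldehydes and the oxa-Michael addition of phenols to β-nitrostyrenes that leads to 2-aryl-3-nitrochromans. Ring C closes in the 6-endo-trig mode, because the nitro group polarises C2=C3 so that only C2 is electrophilic and a 5-exo attack at C3 has no driving force. C2 is controlled by C4: the oxa-Michael step is reversible, so the mixture should drain into the half-chair with the C2 and C4 aryl groups both equatorial (2,4-cis, 2R), and C3 is controlled by amine-mediated epimerisation of its acidic C–H, which places the nitro group equatorial and trans to both neighbours (3S). The step needs one oxygen nucleophile among eight oxygen functions and retention at C4; the first is secured because every other hydroxy group is benzylated. The second is secured because allylic 1,3-strain in 12 holds C4–H in the alkene plane, where it is not acidified, and because 60 °C is kept as the upper limit to suppress loss of the nitromethyl anion through an ortho-quinone methide.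

Step 8
Reactants: 13 (2R,3S,4S)-7-benzyloxy-2-(4-benzyloxyphenyl)-3-nitro-4-(3,5,7,3',4'-penta-O-benzylepicatechin-8-yl)chroman
Product: 15 (2R,4S)-7-benzyloxy-2-(4-benzyloxyphenyl)-4-(3,5,7,3',4'-penta-O-benzylepicatechin-8-yl)chroman-3-one, via sodium nitronate 14 (not isolated)
Conditions: NaOMe (1.1 equiv), THF–MeOH, 0 °C, short; then aq TiCl3 (4 equiv), NH4OAc buffer (about pH 6), 0 °C to rt; crude product used at once
Reagents that add atoms: water, O
Why: Reductive Nef reaction in which trivalent titanium reduces the nitronate through the oxime to the N–H imine, which is hydrolysed at about pH 6, mild enough that C2 and C4, both α to the new carbonyl group, should keep the 2,4-cis (2R,4S) arrangement, which is also the more stable diequatorial one.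

Step 9
Reactants: 15 (2R,4S)-7-benzyloxy-2-(4-benzyloxyphenyl)-4-(3,5,7,3',4'-penta-O-benzylepicatechin-8-yl)chroman-3-one
Product: 16 (2R,3R,4S)-7-benzyloxy-2-(4-benzyloxyphenyl)-4-(3,5,7,3',4'-penta-O-benzylepicatechin-8-yl)chroman-3-ol
Conditions: LiBH(s-Bu)3, LiBr, THF, −78 °C; then H2O
Reagents that add atoms: none
Why: Diastereoselective ketone reduction with a bulky hydride, as used to turn flavan-3-ones into 2,3-cis flavan-3-ols: both aryl groups shield the α face, so hydride should arrive from the β face and place the C3 hydroxy group axial and cis to both neighbours (3R).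

Step 10
Reactants: 16 (2R,3R,4S)-7-benzyloxy-2-(4-benzyloxyphenyl)-4-(3,5,7,3',4'-penta-O-benzylepicatechin-8-yl)chroman-3-ol
Product: 17 target
Conditions: H2 (1 atm), Pd(OH)2/C, THF–MeOH–H2O, rt
Reagents that add atoms: none
Why: Catalytic hydrogenolysis of all seven benzyl ethers under neutral conditions at 1 atm, under which the cyclic benzylic C2–O1 bonds and the C4–C8 bond of flavan-3-ol oligomers are known to persist and no stereocentre is touched.

Compound list
1 | (−)-epicatechin, (2R,3R) | Oc1cc(O)c2c(c1)O[C@H](c1ccc(O)c(O)c1)[C@H](O)C2 | starting material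
2 | 5,7,3',4'-tetra-O-benzyl-(−)-epicatechin | c5c(OCc9ccccc9)cc(OCc9ccccc9)c6c5O[C@H](c7ccc(OCc9ccccc9)c(OCc9ccccc9)c7)[C@H](O)C6 | intermediate
3 | 3,5,7,3',4'-penta-O-benzyl-(−)-epicatechin | c5c(OCc9ccccc9)cc(OCc9ccccc9)c6c5O[C@H](c7ccc(OCc9ccccc9)c(OCc9ccccc9)c7)[C@H](OCc9ccccc9)C6 | intermediate
4 | 8-bromo-penta-O-benzyl-(−)-epicatechin | Brc5c(OCc9ccccc9)cc(OCc9ccccc9)c6c5O[C@H](c7ccc(OCc9ccccc9)c(OCc9ccccc9)c7)[C@H](OCc9ccccc9)C6 | intermediate
5 | 8-lithio-penta-O-benzyl-(−)-epicatechin (not isolated) | [Li]c5c(OCc9ccccc9)cc(OCc9ccccc9)c6c5O[C@H](c7ccc(OCc9ccccc9)c(OCc9ccccc9)c7)[C@H](OCc9ccccc9)C6 | intermediate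
6 | 8-formyl-penta-O-benzyl-(−)-epicatechin | O=Cc5c(OCc9ccccc9)cc(OCc9ccccc9)c6c5O[C@H](c7ccc(OCc9ccccc9)c(OCc9ccccc9)c7)[C@H](OCc9ccccc9)C6 | intermediate
7 | nitromethane | C[N+](=O)[O-] | starting material
8 | 8-[(E)-2-nitrovinyl]-penta-O-benzyl-(−)-epicatechin | [O-][N+](=O)/C=C/c5c(OCc9ccccc9)cc(OCc9ccccc9)c6c5O[C@H](c7ccc(OCc9ccccc9)c(OCc9ccccc9)c7)[C@H](OCc9ccccc9)C6 | intermediate
9 | 3-(benzyloxy)phenol | Oc1cccc(OCc2ccccc2)c1 | starting material
10 | (S)-2-[4-(benzyloxy)-2-hydroxyphenyl]-2-(penta-O-benzylepicatechin-8-yl)-1-nitroethane | [O-][N+](=O)C[C@@H](c2ccc(OCc9ccccc9)cc2O)c5c(OCc9ccccc9)cc(OCc9ccccc9)c6c5O[C@H](c7ccc(OCc9ccccc9)c(OCc9ccccc9)c7)[C@H](OCc9ccccc9)C6 | intermediate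
11 | 4-(benzyloxy)benzaldehyde | O=Cc1ccc(OCc2ccccc2)cc1 | starting material
12 | (E)-1-(4-benzyloxyphenyl)-2-nitro-3-[4-(benzyloxy)-2-hydroxyphenyl]-3-(penta-O-benzylepicatechin-8-yl)prop-1-ene, (S) at the diarylmethine (not isolated) | [O-][N+](=O)/C(=C/c1ccc(OCc9ccccc9)cc1)[C@@H](c2ccc(OCc9ccccc9)cc2O)c5c(OCc9ccccc9)cc(OCc9ccccc9)c6c5O[C@H](c7ccc(OCc9ccccc9)c(OCc9ccccc9)c7)[C@H](OCc9ccccc9)C6 | intermediate
13 | (2R,3S,4S)-3-nitroflavan, 2,3-trans-3,4-trans, 2,4-cis, heptabenzyl ether | C(c9ccccc9)Oc1ccc([C@H]2Oc3cc(OCc9ccccc9)ccc3[C@@H](c5c(OCc9ccccc9)cc(OCc9ccccc9)c6c5O[C@H](c7ccc(OCc9ccccc9)c(OCc9ccccc9)c7)[C@H](OCc9ccccc9)C6)[C@@H]2[N+](=O)[O-])cc1 | intermediate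
14 | sodium nitronate of 13 (not isolated) | C(c9ccccc9)Oc1ccc([C@H]2Oc3cc(OCc9ccccc9)ccc3[C@@H](c5c(OCc9ccccc9)cc(OCc9ccccc9)c6c5O[C@H](c7ccc(OCc9ccccc9)c(OCc9ccccc9)c7)[C@H](OCc9ccccc9)C6)C2=[N+]([O-])[O-])cc1.[Na+] | intermediate
15 | (2R,4S)-2,4-cis-diarylchroman-3-one, heptabenzyl ether | C(c9ccccc9)Oc1ccc([C@H]2Oc3cc(OCc9ccccc9)ccc3[C@@H](c5c(OCc9ccccc9)cc(OCc9ccccc9)c6c5O[C@H](c7ccc(OCc9ccccc9)c(OCc9ccccc9)c7)[C@H](OCc9ccccc9)C6)C2=O)cc1 | intermediate
16 | (2R,3R,4S)-all-cis flavan-3-ol, heptabenzyl ether of the target | C(c9ccccc9)Oc1ccc([C@H]2Oc3cc(OCc9ccccc9)ccc3[C@@H](c5c(OCc9ccccc9)cc(OCc9ccccc9)c6c5O[C@H](c7ccc(OCc9ccccc9)c(OCc9ccccc9)c7)[C@H](OCc9ccccc9)C6)[C@H]2O)cc1 | intermediate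
17 | target, (2R,3R,4S) upper unit and (2R,3R) lower unit | Oc1ccc([C@H]2Oc3cc(O)ccc3[C@@H](c3c(O)cc(O)c4c3O[C@H](c3ccc(O)c(O)c3)[C@H](O)C4)[C@H]2O)cc1 | target

Total step count: 10. Longest linear sequence: 10 steps (1 to 17).

Steps most likely to fail

Step 7. The condensation may stall, because C3 is flanked by a doubly ortho-substituted diarylmethine and the aldehyde is electron-rich. Prolonged warming in the amine buffer may also erode C4 by reversible loss of the nitromethyl anion. The fallback builds ring C first and brings in ring D last; it sets out from 4 and comes back at 13.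
- 11 and 7 are condensed with NH4OAc to (E)-1-(benzyloxy)-4-(2-nitrovinyl)benzene F1.
- F1 and commercial 4-(benzyloxy)-2-hydroxybenzaldehyde are joined under DABCO by the known oxa-Michael/Henry/dehydration sequence to racemic 7-(benzyloxy)-2-[4-(benzyloxy)phenyl]-3-nitro-2H-chromene F2.
- Aryllithium 5, made from 4 as in step 4, is added in conjugate fashion to C4 of F2 at −78 °C and the nitronate is quenched with AcOH.
- Catalytic DBU then equilibrates C2 and C3 to the all-equatorial arrangement. This should give 13 together with the (2S,3R,4R) diastereomer of 13 F3, and the two are separated by chromatography.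

Step 6. Conversion may be low, because the 2,4,6-trialkoxyaryl nitroalkene is a weak and hindered acceptor. Attack para to the phenol OH or poor facial selectivity may add to the loss. The fallback reverses the polarity so that ring D is the nucleophile; it sets out from 4 and comes back at 10.
- Commercial 4-(benzyloxy)-2-hydroxybenzaldehyde and 7 are condensed with NH4OAc to (E)-5-(benzyloxy)-2-(2-nitrovinyl)phenol F4.
- F4 is silylated with TBSCl and imidazole to its tert-butyldimethylsilyl ether F5.
- Aryllithium 5 from 4 is added to F5 in toluene at −78 °C in the presence of one enantiomer of 1,2-dimethoxy-1,2-diphenylethane. This is the known chiral-diether-mediated asymmetric conjugate addition of aryllithiums to nitroalkenes.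
- After an AcOH quench the O-silyl ether of 10 F6 is freed from any C4 epimer by chromatography, and TBAF buffered with AcOH releases 10.

Step 8. The strained nitronate may open by retro-oxa-Michael cleavage before it is reduced, and the ketone may enolise toward C2 or C4 and lose configuration. The fallback avoids any nitronate; it sets out from 13 and comes back at 15.
- NiCl2·6H2O and NaBH4 in THF–MeOH at 0 °C reduce the nitro group with retention to the (2R,3S,4S)-3-aminoflavan F7.
- F7 condenses with 3,5-di-tert-butyl-1,2-benzoquinone and, after the spontaneous prototropic shift of this biomimetic transamination, gives the N-(3,5-di-tert-butyl-2-hydroxyphenyl) ketimine of 15 F8.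
- Aqueous oxalic acid in THF hydrolyses F8 to 15.

Further compounds
F1 | step 7 | (E)-1-(benzyloxy)-4-(2-nitrovinyl)benzene | [O-][N+](=O)/C=C/c1ccc(OCc2ccccc2)cc1
F2 | step 7 | racemic 7-(benzyloxy)-2-[4-(benzyloxy)phenyl]-3-nitro-2H-chromene | [O-][N+](=O)C1=Cc2ccc(OCc3ccccc3)cc2OC1c1ccc(OCc2ccccc2)cc1
F3 | step 7 | (2S,3R,4R) diastereomer of 13 | C(c9ccccc9)Oc1ccc([C@@H]2Oc3cc(OCc9ccccc9)ccc3[C@H](c5c(OCc9ccccc9)cc(OCc9ccccc9)c6c5O[C@H](c7ccc(OCc9ccccc9)c(OCc9ccccc9)c7)[C@H](OCc9ccccc9)C6)[C@H]2[N+](=O)[O-])cc1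
F4 | step 6 | (E)-5-(benzyloxy)-2-(2-nitrovinyl)phenol | [O-][N+](=O)/C=C/c1ccc(OCc2ccccc2)cc1O
F5 | step 6 | tert-butyldimethylsilyl ether of F4 | [O-][N+](=O)/C=C/c1ccc(OCc2ccccc2)cc1O[Si](C)(C)C(C)(C)C
F6 | step 6 | O-(tert-butyldimethylsilyl) ether of 10, (S) at C4 | [O-][N+](=O)C[C@@H](c2ccc(OCc9ccccc9)cc2O[Si](C)(C)C(C)(C)C)c5c(OCc9ccccc9)cc(OCc9ccccc9)c6c5O[C@H](c7ccc(OCc9ccccc9)c(OCc9ccccc9)c7)[C@H](OCc9ccccc9)C6
F7 | step 8 | (2R,3S,4S)-3-aminoflavan, heptabenzyl ether | C(c9ccccc9)Oc1ccc([C@H]2Oc3cc(OCc9ccccc9)ccc3[C@@H](c5c(OCc9ccccc9)cc(OCc9ccccc9)c6c5O[C@H](c7ccc(OCc9ccccc9)c(OCc9ccccc9)c7)[C@H](OCc9ccccc9)C6)[C@@H]2N)cc1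
F8 | step 8 | N-(3,5-di-tert-butyl-2-hydroxyphenyl) ketimine of 15 | C(c9ccccc9)Oc1ccc([C@H]2Oc3cc(OCc9ccccc9)ccc3[C@@H](c5c(OCc9ccccc9)cc(OCc9ccccc9)c6c5O[C@H](c7ccc(OCc9ccccc9)c(OCc9ccccc9)c7)[C@H](OCc9ccccc9)C6)C2=Nc4cc(C(C)(C)C)cc(C(C)(C)C)c4O)cc1
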